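The data come from a simulation with constants of no real substance; the scatter is artificial.

At early times the north run looked idle: it still showed 0 % left-handed product at 30.0 min, though its partner feed had ended at 25 min.

| setting | north-east | north | south-east | eta | beta |
|---|---|---|---|---|---|
| left-handed substrate | 0.30 M | 0.30 M | 0.30 M | 0.30 M | 0.30 M |
| right-handed substrate | 0.30 M | 0.30 M | 0.30 M | 0.30 M | 0.30 M |
| partner | 0.33 M (fed, over 25 min) | 0.33 M (fed, over 25 min) | 0.49 M (fed, over 25 min) | 0.330 M (fed, over 25 min) | 0.330 M (fed, over 15 min) |
| precatalyst | 3 mM | 3 mM | 3 mM | 3.0 mM | 3.0 mM |
| impurity | 0.92 mM | 1.5 mM | 0.66 mM | 0.66 mM | 0.66 mM |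
| remark | run made earlier; the fed solution adds 0.10 times the starting volume | run made earlier; the fed solution adds 0.10 times the starting volume | run made earlier; the fed solution adds 0.10 times the starting volume | the fed solution adds 0.10 times the starting volume | the fed solution adds 0.10 times the starting volume |
| time |  |  |  | 1.5 h | 1.5 h |

| run | time / min | right-handed substrate / % | left-handed substrate / % | left-handed product / % |
|---|---|---|---|---|
| north-east | 8.00 | 49 | 50 | 0 |
| north-east | 15.0 | 49 | 52 | 0 |
| north-east | 30.0 | 52 | 43 | 4 |
| north-east | 60.0 | 50 | 35 | 16 |
| north-east | 120 | 52 | 17 | 30 |
| north | 8.00 | 48 | 49 | 0 |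
| north | 15.0 | 51 | 51 | 1 |
| north | 30.0 | 49 | 49 | 0 |
| north | 60.0 | 51 | 41 | 6 |
| north | 120 | 48 | 23 | 27 |
| south-east | 10.0 | 49 | 54 | 1 |
| south-east | 25.0 | 48 | 50 | 7 |
| south-east | 50.0 | 48 | 28 | 24 |
| south-east | 80.0 | 46 | 16 | 35 |
| south-east | 120 | 47 | 10 | 41 |

(each reading ± 2 percentage points)

- free catalyst is single-handed; left-handed substrate and right-handed substrate are mirror images of each other, charged as a racemate, each of them at the stated concentration
- charges are per starting volume, the dose included; the dosed solution carries all of it
- an excess is the difference of the two amounts in percent of their sum
- an excess is below zero if the other one leads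

- the winner by excess of right-handed substrate over left-handed substrate among what is left of the two; "neither" if no more than 2 percentage points parts them (eta / beta / neither)
- excess of right-handed substrate over left-handed substrate among what is left of the two at the end, eta
- excess of right-handed substrate over left-handed substrate among what is left of the two at the end, beta

I first asked what the north run's lag measured. I supposed that the precatalyst releases free catalyst by a first-order step and that the impurity destroys it one for one. For eta and beta the impurity charge is 22.0 % of the precatalyst charge. I call this share the catalyst debt. Under that supposition, the lag is the release half-life times ln(1/(1 − debt))/ln(2).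

How long is the release half-life? The north run's debt is 50.0 %, half of its precatalyst charge, so by that supposition its lag is one half-life. I read that lag as lying between 30.0 min and 60.0 min and took 45.0 min. For eta and beta the lag is then 16.1 min.

Does the dosing time matter? Beta's feed ended at 15 min, before my estimated lag was over. Eta's feed ran on to 25 min, so eta was short of partner for a while. I took the rate as proportional to partner. The shortfall shrinks linearly, and this triangle integrates to 1.57 min of working time.

The forecast said neither, with 38.5 % for eta and 39.5 % for beta. It put eta's loss at “costing only about 1 min of effective time”, where my triangle gave 1.57 min. Scaled by working time, my loss is worth 0.84 percentage points of the forecast's excess for beta, less than the margin of 2 points. So I also expected neither.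

The flask gave neither: 38.3 % for eta and 38.5 % for beta.

    partner + free catalyst + left-handed substrate → free catalyst + left-handed product (k = 80.0 /M²/min)
    partner + free catalyst + right-handed substrate → free catalyst + right-handed product (k = 1.76 /M²/min)
    free catalyst + impurity → spent catalyst (k = 9540 /M/min)
    2 free catalyst ⇌ resting dimer (K = 500 /M, k = 23.8 /M/min)
    precatalyst → free catalyst (k = 0.0186 /min)

Eta held 22.0 % of the catalyst charged as spent catalyst at 1.50 h, beside a debt of 22.0 %. Drawing out the feed changed little. The neighbouring flask was eta with 0.0011 M impurity. Its debt is 36.7 %, and the same reckoning gives a lag of 29.7 min, longer than eta's. It held 36.7 % as spent catalyst at 1.50 h. Its left-handed substrate stood at 26.6 %, and its excess reached 29.9 %, less than eta's.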